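## Structural features

The target is a bicyclic neolignan: a dihydrofuran ring B (O1, C2, C3, C3a, C7a) fused along C3a–C7a to a six-membered carbocyclic ring A (C3a, C4, C5, C6, C7, C7a), which is not aromatic but a linearly conjugated cyclohexa-2,4-dienone (C4=C3a, C7a=C7, C6=O). C2 carries a 3,4,5-trimethoxyphenyl group and C3 a methyl group on neighbouring stereocentres that are trans (2S,3S). The third stereocentre, quaternary C5 (R, methoxy and allyl, allyl on the face of the C2 aryl group), is separated from them by the flat dienone. Ring A bears oxygen on four consecutive carbons: C5 (OMe), C6 (C=O), C7 (OMe) and C7a (O1). The dienone is the dearomatised form of a 2,6-dimethoxyphenol and is the fragile part, since the allyl group can move by [3,3] shifts to C3a or to the C6 oxygen and the diene can dimerise, while the benzylic C2–O1 ether tolerates base better than strong acid. The real difficulty is a fully substituted, tetra-oxygenated benzene joined to two contiguous stereocentres, followed by a dearomatising C-allylation at a methoxy-bearing carbon that receives no stereochemical guidance. The key step exploits C7a (O1) and C7 (OMe) as adjacent oxygenated carbons next to the C6 oxygen: two vicinal C–O bonds of this kind are what a C7–C7a aryne leaves behind when the C2 oxygen adds at C7a and an oxygen electrophile quenches the carbanion at C7.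

## Logic of the disconnections

**13 to 12.** The first cut is the C5–CH2 bond of the allyl group, which at the same time returns ring A to the aromatic state with a free hydroxyl at C6. The cut is made here because the dienone is the least stable part and should exist only in the final step. The gain is the loss of the quaternary stereocentre and of all dienone reactivity. The demand is that the forward step oxidises 12 to a ring electrophile and steers an allyl nucleophile to C5 and not to C7 or C3a. Nothing in 12 can be expected to control the C5 configuration, so a separation of epimers is accepted.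

**12 to 11 to 10.** Two O–C bonds are cut without change of skeleton: the C6 hydroxyl of 12 is traced to the acetal oxygen of 11 (O–CH2), and the C7 methyl ether of 11 to the free hydroxyl of 10 (O–CH3). The reason is the differentiation of three neighbouring oxygens. The C6 oxygen must stay masked while C7 is methylated, and the mask must survive and assist organolithium chemistry. A methoxymethyl acetal does this: it cannot migrate to carbon as a silyl or carbamoyl group would, and it is not lithiated as a benzyl ether would be. The gain is that 10 shows the C7 oxygen as a free hydroxyl, which is what an oxidative quench of a C7 carbanion delivers. The demand is methylation before unmasking and an acid mild enough for the C2–O1 bond.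

**10 to 6.** The strategic cut removes two bonds on neighbouring carbons, O1–C7a and C7–O, through the aryne 7. In 6, C7a carries fluorine and C7 carries hydrogen between that fluorine and the acetal oxygen. Ring B is opened and one oxygen is removed, leaving an acyclic 1,2-diarylpropanol with a simple fluoroarene. The forward step must metalate C7 selectively, generate 7, close the five-membered ring faster than any intermolecular addition, and carry the carbanion 8 through 9 to the C–O bond, with C2 and C3 as spectators.

**6 to 5.** The carbinol C–H bond is cut, and with it C2 is allowed to become configurationally labile in the racemic ketone 5. The reason is that the C2 hydrogen of 5 is acidic, so one catalytic reduction under dynamic kinetic resolution can set both stereocentres. Two stereocentres are traded for none. Enolisation must outpace reduction, and the catalyst must combine face selectivity at the carbonyl with a clear preference for one enantiomer of 5. The required (1S,2S) isomer is the Felkin-type one, so catalyst and substrate preferences can be matched.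

**5 to 3 and 4.** The bond between the ketone α-carbon and the fluoroaryl ring (C3–C3a of the target) is cut. This divides 5 into an enolate partner and an aryl bromide of similar size and is the point of convergence. The demand is a single arylation of a propiophenone by an electron-rich, ortho-fluorinated bromide in the presence of the acetal.

**3 to 2 to 1.** The acetal O–CH2 bond and the C–Br bond are cut, leading to 1. Bromination para to the hydroxyl fixes the pattern that later places fluorine at C7a, hydrogen at C7 and methoxy at C5. The demand is regioselective bromination and an acetal-forming method that does not use chloromethyl methyl ether.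

## Other disconnections considered

**Alternative 1:** The cut is C7a–C3a, C4–C5 and C5–C6, so that ring A is assembled from a carbene carbon (C7a), a methoxyvinyl unit (C7, C6), carbon monoxide (C5) and an alkyne (C4, C3a), while ring B closes through the oxygen tether. In the forward sense the alkynol A1 would be installed as the alkoxy group of the zerovalent chromium carbene complex A2, made from Cr(CO)6. Warming A2 should insert the alkyne and CO and electrocyclise to the dihydrobenzofuranol A3.
- In its favour: two rings and three C–C bonds form in one operation, the tether overrides the usual alkyne regiochemistry, both stereocentres come in with A1 (a reagent-controlled allenylmetal addition to the aryl aldehyde), and no aryl halide or cryogenic base is needed.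
- Against it here: A3 has oxygen only at C5 and C7. The C6 oxygen would have to be added afterwards (O-methylation, then lithiation between the two methoxy groups and borate oxidation) to reach 12. The benzannulation must also work through a two-carbon tether, the least favourable length, and it needs stoichiometric chromium, CO and an air-sensitive carbene.
- Comparison: in bonds formed per step the alternative is the better plan. In stereocontrol it is the equal of the chosen plan, since both fix C2 and C3 before ring B closes. In step count to 12 the two are about equal. The chosen plan is preferred because its key step delivers the complete oxygen pattern of ring A with LiTMP, B(OMe)3 and H2O2 instead of a toxic stoichiometric metal, and because a five-membered exo closure onto an aryne is mechanistically less doubtful than a tethered benzannulation at its ring-size limit.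

**Alternative 2:** The cut is C2–C3. In the forward sense the aryldiazoacetate A4 would be decomposed by Rh2(R-PTTL)4 or its enantiomer, a chiral divalent rhodium carboxylate. The carbenoid should insert into the benzylic C–H bond next to the ether oxygen and give the 2,3-cis ester A5.
- In its favour: it is a catalytic asymmetric C–H functionalisation that creates both stereocentres from an achiral substrate, on a C–H bond doubly activated by oxygen and an electron-rich aryl group. On catalyst-controlled stereogenesis it is at least the equal of the chosen dynamic kinetic resolution and does not depend on substrate epimerisation.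
- Against it here: A5 is cis and would need epimerisation at C3. Its C3 substituent is an ester that needs three further steps (reduction, activation, hydride displacement) to become methyl. Ring A lacks the C5 oxygen, which means desilylation, halogenation at C5 and copper-mediated methoxylation or an equivalent sequence. Diazo transfer brings an energetic reagent and intermediate.
- Comparison: structurally the chosen key step works on the final carbon skeleton with the C3 methyl and all ring A oxygens in place, whereas A5 needs repair at C3 and at C5. The steps after the alternative's key step alone would outnumber the whole chosen route.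

**Alternative 3:** The cut is C3–C3a in the sense of a ring contraction. In the forward sense PhI(OAc)2 with HC(OMe)3 and H2SO4 would convert the (2S)-flavanone A6 into the trans ester A7, by shift of ring A from the carbonyl carbon to C3.
- In its favour: the 2,3-trans relationship arises directly, which equals the chosen plan on relative configuration. The reagents are metal-free and inexpensive and no cryogenic step is needed, which is better operationally.
- Against it here: A6 must first be made enantioenriched, and its C2 centre can be lost by acid-induced opening to the chalcone. The electron-rich 2-aryl group can migrate in competition with ring A. The ester again needs three steps to become methyl, the benzyl ether must be removed, and the C5 oxygen is missing as in alternative 2.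
- Comparison: the mechanism is simple, but the configurational risk at C2 under strong acid has no counterpart in the chosen plan, where C2–O is never broken. The step count is clearly higher.

Key step: step 5

Assumption: benzofuran numbering (O1, C2, C3, C3a, C4 to C7, C7a) is used for ring atoms throughout, also for the acyclic precursors; CIP analysis of the target gives (2S,3S,5R), and the (1S,2S) alcohol 6 maps onto (2S,3S) because ring closure leaves both centres untouched.

Remark: the methoxymethyl ether is made from dimethoxymethane by acid-catalysed exchange, so chloromethyl methyl ether is not handled.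

## Route

**Step 1**
Reactants: 1 5-fluoro-2-methoxyphenol
Product: 2 4-bromo-5-fluoro-2-methoxyphenol
Conditions: NBS (1.05 equiv), MeCN, 0 °C → rt
Reagents that add atoms: N-bromosuccinimide, O=C1CCC(=O)N1Br
Why: Electrophilic aromatic bromination; the free hydroxyl is the strongest donor and its para position, which is also ortho to fluorine, is the doubly activated and least hindered site, so monobromination is expected there.

**Step 2**
Reactants: 2 4-bromo-5-fluoro-2-methoxyphenol
Product: 3 1-bromo-2-fluoro-5-methoxy-4-(methoxymethoxy)benzene
Conditions: CH2(OMe)2 (excess), TsOH·H2O (cat.), CH2Cl2, reflux through 4 Å molecular sieves (Soxhlet)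
Reagents that add atoms: dimethoxymethane, COCOC
Why: Acid-catalysed transacetalisation of the phenol with dimethoxymethane, driven by removal of methanol on the sieves; it installs the base-stable, lithium-coordinating MOM group without chloromethyl methyl ether.

**Step 3**
Reactants: 3 1-bromo-2-fluoro-5-methoxy-4-(methoxymethoxy)benzene; 4 1-(3,4,5-trimethoxyphenyl)propan-1-one
Product: 5 rac-2-[2-fluoro-5-methoxy-4-(methoxymethoxy)phenyl]-1-(3,4,5-trimethoxyphenyl)propan-1-one
Conditions: Pd(OAc)2 (2 mol %), XPhos (4 mol %), NaOtBu (1.3 equiv), toluene, 80 °C
Reagents that add atoms: none
Why: Palladium-catalysed ketone α-arylation (Buchwald–Hartwig type): zerovalent palladium inserts into the C–Br bond, the sodium enolate of 4 transmetalates and reductive elimination forms the aryl–Cα bond. The tertiary α-carbon of 5 blocks a second arylation, the C–F bond and the acetal are inert, and the new stereocentre is deliberately racemic.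

**Step 4**
Reactants: 5 rac-2-[2-fluoro-5-methoxy-4-(methoxymethoxy)phenyl]-1-(3,4,5-trimethoxyphenyl)propan-1-one
Product: 6 (1S,2S)-2-[2-fluoro-5-methoxy-4-(methoxymethoxy)phenyl]-1-(3,4,5-trimethoxyphenyl)propan-1-ol
Conditions: RuCl[(S,S)-TsDPEN](p-cymene) (2 mol %), HCO2H/Et3N (1:2), MeCN, 40 °C
Reagents that add atoms: none
Why: Noyori–Ikariya asymmetric transfer hydrogenation under dynamic kinetic resolution: the α-hydrogen of 5 is benzylic and α to the carbonyl, so the enantiomers interconvert by enolisation in the amine-rich formate medium, while the (S,S)-catalyst delivers hydride to the carbonyl face that gives the (1S) carbinol and does so fastest for the (2S)-ketone, where this is also the Felkin–Anh face. C1 is thus set by the catalyst and C2 by the matched pairing of catalyst and substrate, which should give the like (1S,2S) isomer.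

**Step 5**
Reactants: 6 (1S,2S)-2-[2-fluoro-5-methoxy-4-(methoxymethoxy)phenyl]-1-(3,4,5-trimethoxyphenyl)propan-1-ol
Product: 10 (2S,3S)-5-methoxy-6-(methoxymethoxy)-3-methyl-2-(3,4,5-trimethoxyphenyl)-2,3-dihydro-1-benzofuran-7-ol, via aryne alkoxide 7 (not isolated), via C7 aryllithium 8 (not isolated), via lithium arylborate 9 (not isolated)
Conditions: LiTMP (3 equiv), THF, −78 → −20 °C; B(OMe)3 (5 equiv), −78 → 0 °C; AcOH, 30 % H2O2, 0 °C → rt
Reagents that add atoms: hydrogen peroxide, OO
Why: LiTMP first forms the lithium alkoxide and then removes the C7 proton, the most acidic ring hydrogen because it lies between fluorine and the MOM ether, which also guides the base by coordination; on warming, the ortho-lithiated fluoroarene expels LiF to give the C7–C7a aryne 7. The tethered alkoxide adds to C7a in a 5-exo-dig closure that forms O1–C7a and ring B; addition at C7 would need a six-membered endo closure and would place the carbanion away from the inductively stabilising C6 oxygen, so ring size and aryne polarisation both point to C7a. The resulting aryllithium 8, held between O1 and the chelating MOM oxygen, is captured by B(OMe)3 as the borate 9, and H2O2 then triggers the 1,2-shift of the aryl group from boron to oxygen that forms the C7–O bond. The closest known reaction type is the anionic aryne cyclisation of tethered alkoxides, amides or carbanions with electrophilic trapping of the new aryllithium, combined with the standard borylation and oxidation of aryllithiums. No stereocentre is created: the C2–O bond of 6 is never broken, so O1–C7a forms with retention at C2, and C3–H is not acidic enough to be touched, so the trans relationship set in step 4 is carried into 10. The step needs site-selective metalation (C7 over C4 and over the trimethoxyphenyl ring), which the flanking F and OMOM groups secure, and intramolecular oxygen addition in preference to amide addition, which the hindered tetramethylpiperidide and the five-membered transition state secure. It also needs the aryllithium to survive until it meets the borate ester, which is why the mixture is recooled before B(OMe)3 is added in excess.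

**Step 6**
Reactants: 10 (2S,3S)-5-methoxy-6-(methoxymethoxy)-3-methyl-2-(3,4,5-trimethoxyphenyl)-2,3-dihydro-1-benzofuran-7-ol
Product: 11 (2S,3S)-5,7-dimethoxy-6-(methoxymethoxy)-3-methyl-2-(3,4,5-trimethoxyphenyl)-2,3-dihydro-1-benzofuran
Conditions: MeI (1.5 equiv), K2CO3 (2 equiv), acetone, 40 °C
Reagents that add atoms: iodomethane, CI
Why: Williamson etherification of the only free hydroxyl (phenoxide at C7, SN2 on MeI); the acetal, the aryl ethers and both stereocentres are untouched by the mild base.

**Step 7**
Reactants: 11 (2S,3S)-5,7-dimethoxy-6-(methoxymethoxy)-3-methyl-2-(3,4,5-trimethoxyphenyl)-2,3-dihydro-1-benzofuran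
Product: 12 (2S,3S)-5,7-dimethoxy-3-methyl-2-(3,4,5-trimethoxyphenyl)-2,3-dihydro-1-benzofuran-6-ol
Conditions: aq. HCl (cat.), MeOH, 40 °C
Reagents that add atoms: none
Why: Acid-catalysed acetal exchange with methanol removes the phenolic MOM group much faster than aryl methyl ethers or the dihydrofuran react. Should the benzylic C2–O1 bond ionise reversibly, reclosure returns the more stable trans ring because C3 is not touched.

**Step 8**
Reactants: 12 (2S,3S)-5,7-dimethoxy-3-methyl-2-(3,4,5-trimethoxyphenyl)-2,3-dihydro-1-benzofuran-6-ol
Product: 13 (2S,3S,5R)-5,7-dimethoxy-3-methyl-5-(prop-2-en-1-yl)-2-(3,4,5-trimethoxyphenyl)-3,5-dihydro-1-benzofuran-6(2H)-one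
Conditions: PhI(OCOCF3)2 (1.1 equiv), allylSiMe3 (5 equiv), CH2Cl2, −78 → −40 °C; chromatography (C5 epimers separated)
Reagents that add atoms: allyltrimethylsilane, C=CC[Si](C)(C)C
Why: λ3-Iodane-mediated oxidative dearomatisation with Hosomi–Sakurai-type allyl transfer: the phenol oxygen binds iodine, loss of PhI turns ring A into a phenoxonium-type electrophile with charge at the methoxy-bearing ortho carbons, and the allylsilane should attack C5, which is flanked by C4–H instead of the ring fusion and leads to the dienone conjugated with O1, before silicon is lost. C5 lies across a flat ring from C2 and C3, so both epimers are expected and the (5R) isomer is obtained by chromatography, with the product kept cold and free of acid to prevent [3,3] shifts of the allyl group.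

## Compound list

1 | 5-fluoro-2-methoxyphenol | COc1ccc(F)cc1O | starting material
2 | 4-bromo-5-fluoro-2-methoxyphenol | COc1cc(Br)c(F)cc1O | intermediate
3 | 1-bromo-2-fluoro-5-methoxy-4-(methoxymethoxy)benzene | COCOc1cc(F)c(Br)cc1OC | intermediate
4 | 1-(3,4,5-trimethoxyphenyl)propan-1-one | CCC(=O)c1cc(OC)c(OC)c(OC)c1 | starting material
5 | rac-2-[2-fluoro-5-methoxy-4-(methoxymethoxy)phenyl]-1-(3,4,5-trimethoxyphenyl)propan-1-one | CC(C(=O)c1cc(OC)c(OC)c(OC)c1)c1cc(OC)c(OCOC)cc1F | intermediate
6 | (1S,2S)-2-[2-fluoro-5-methoxy-4-(methoxymethoxy)phenyl]-1-(3,4,5-trimethoxyphenyl)propan-1-ol | O[C@H](c1cc(OC)c(OC)c(OC)c1)[C@H](c1cc(OC)c(OCOC)cc1F)C | intermediate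
7 | lithium (1S,2S)-2-[2,3-didehydro-5-methoxy-4-(methoxymethoxy)phenyl]-1-(3,4,5-trimethoxyphenyl)propan-1-olate (C7–C7a aryne) | [Li]O[C@H](c1cc(OC)c(OC)c(OC)c1)[C@H](C1=CC(OC)=C(OCOC)C#C1)C | intermediate (not isolated)
8 | [(2S,3S)-5-methoxy-6-(methoxymethoxy)-3-methyl-2-(3,4,5-trimethoxyphenyl)-2,3-dihydro-1-benzofuran-7-yl]lithium | [Li]c1c(OCOC)c(OC)cc2c1O[C@H](c1cc(OC)c(OC)c(OC)c1)[C@H]2C | intermediate (not isolated)
9 | lithium trimethoxy[(2S,3S)-5-methoxy-6-(methoxymethoxy)-3-methyl-2-(3,4,5-trimethoxyphenyl)-2,3-dihydro-1-benzofuran-7-yl]borate | [Li+].CO[B-](OC)(OC)c1c(OCOC)c(OC)cc2c1O[C@H](c1cc(OC)c(OC)c(OC)c1)[C@H]2C | intermediate (not isolated)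
10 | (2S,3S)-5-methoxy-6-(methoxymethoxy)-3-methyl-2-(3,4,5-trimethoxyphenyl)-2,3-dihydro-1-benzofuran-7-ol | COCOc1c(OC)cc2c(c1O)O[C@H](c1cc(OC)c(OC)c(OC)c1)[C@H]2C | intermediate
11 | (2S,3S)-5,7-dimethoxy-6-(methoxymethoxy)-3-methyl-2-(3,4,5-trimethoxyphenyl)-2,3-dihydro-1-benzofuran | COCOc1c(OC)cc2c(c1OC)O[C@H](c1cc(OC)c(OC)c(OC)c1)[C@H]2C | intermediate
12 | (2S,3S)-5,7-dimethoxy-3-methyl-2-(3,4,5-trimethoxyphenyl)-2,3-dihydro-1-benzofuran-6-ol | COc1cc2c(c(OC)c1O)O[C@H](c1cc(OC)c(OC)c(OC)c1)[C@H]2C | intermediate
13 | (2S,3S,5R)-5,7-dimethoxy-3-methyl-5-(prop-2-en-1-yl)-2-(3,4,5-trimethoxyphenyl)-3,5-dihydro-1-benzofuran-6(2H)-one | C=CC[C@@]1(OC)C=C2C(=C(OC)C1=O)O[C@H](c1cc(OC)c(OC)c(OC)c1)[C@H]2C | target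

## Step count and least certain steps

Total step count: 8. Longest linear sequence: 8 steps (1 to 13); 4 is used as purchased and enters at step 3.

**Step 5 (key step).** The most likely failure is loss of the C7 oxygen: the aryllithium 8 may be reprotonated by tetramethylpiperidine or the solvent before it meets the borate ester, or borate formation may be incomplete in the crowded lithium aggregate. Intermolecular addition of the amide to 7 is a lesser risk. The fallback divides the relay into two operations. Setting out from 6, the LiTMP-mediated aryne cyclisation alone, quenched with methanol, would give (2S,3S)-5-methoxy-6-(methoxymethoxy)-3-methyl-2-(3,4,5-trimethoxyphenyl)-2,3-dihydro-1-benzofuran F1. A separate directed ortho-metalation of F1 with n-BuLi in THF (C7–H is the only ring hydrogen between two oxygens, O1 and the MOM ether), followed by B(OMe)3 and H2O2, rejoins the route at 10.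

**Step 8.** The most likely failures are allyl transfer to C7 or C3a instead of C5, oxidative consumption of the allylsilane by the iodane, Diels–Alder dimerisation of the dienone, and acid-promoted migration of the allyl group. The absence of facial control also limits the throughput. The fallback separates oxidation from C–C bond formation. Setting out from 12, PhI(OAc)2 in MeOH at 0 °C, the usual way from 2-methoxyphenols to ortho-quinone monoketals, would give (2S,3S)-5,5,7-trimethoxy-3-methyl-2-(3,4,5-trimethoxyphenyl)-3,5-dihydro-1-benzofuran-6(2H)-one F2, whose regiochemistry can be checked before the allyl group is spent. Ionisation of the C5 ketal of F2 with TMSOTf in CH2Cl2 at −78 °C in the presence of allylSiMe3 (Hosomi–Sakurai substitution of a ketal) then replaces one methoxy group by allyl and returns to the route at 13, again after separation of the C5 epimers.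

**Step 3.** The most likely failures are slow oxidative addition into the electron-rich bromide 3 and, under NaOtBu at 80 °C, aldol self-condensation of 4 or hydrodebromination of 3. The fallback reverses the polarity of the partners. Setting out from 4, bromination with CuBr2 in EtOAc at reflux would give 2-bromo-1-(3,4,5-trimethoxyphenyl)propan-1-one F3. Setting out from 3, magnesium insertion in the presence of LiCl and ZnCl2 in THF, which transmetalates the ortho-fluoroaryl Grignard species as it forms, would give chlorido[2-fluoro-5-methoxy-4-(methoxymethoxy)phenyl]zinc F4. A Negishi coupling of F3 with F4, catalysed by NiCl2·glyme with an achiral pybox ligand at −20 °C, forms the same aryl–Cα bond without strong base and returns to the route at 5.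

**Step 4.** The most likely failure is that enolisation of 5 is slower than hydride transfer, because the α-carbon is tertiary and carries an ortho-substituted aryl group. The mismatched enantiomer would then be reduced as well, with erosion of diastereomeric and enantiomeric purity. The fallback sets C2 before the reduction instead of during it. Setting out from 3 and 4, the bromoketone F3 and the arylzinc F4 of the preceding fallback are coupled with NiCl2·glyme and a chiral pybox ligand (stereoconvergent Negishi arylation of a racemic α-bromoketone, run cold and without base so that the new tertiary centre is not epimerised) to give (2S)-2-[2-fluoro-5-methoxy-4-(methoxymethoxy)phenyl]-1-(3,4,5-trimethoxyphenyl)propan-1-one F5. Felkin–Anh-controlled reduction of F5 with LiBH(s-Bu)3 in THF at −78 °C then sets C1 and returns to the route at 6.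

## Further compounds

F1 | step 5 | (2S,3S)-5-methoxy-6-(methoxymethoxy)-3-methyl-2-(3,4,5-trimethoxyphenyl)-2,3-dihydro-1-benzofuran | COCOc1c(OC)cc2c(c1)O[C@H](c1cc(OC)c(OC)c(OC)c1)[C@H]2C
F2 | step 8 | (2S,3S)-5,5,7-trimethoxy-3-methyl-2-(3,4,5-trimethoxyphenyl)-3,5-dihydro-1-benzofuran-6(2H)-one | COC1(OC)C=C2C(=C(OC)C1=O)O[C@H](c1cc(OC)c(OC)c(OC)c1)[C@H]2C
F3 | step 3 | 2-bromo-1-(3,4,5-trimethoxyphenyl)propan-1-one (racemic) | CC(Br)C(=O)c1cc(OC)c(OC)c(OC)c1
F4 | step 3 | chlorido[2-fluoro-5-methoxy-4-(methoxymethoxy)phenyl]zinc | COCOc1cc(F)c([Zn]Cl)cc1OC
F5 | step 4 | (2S)-2-[2-fluoro-5-methoxy-4-(methoxymethoxy)phenyl]-1-(3,4,5-trimethoxyphenyl)propan-1-one | O=C(c1cc(OC)c(OC)c(OC)c1)[C@H](c1cc(OC)c(OCOC)cc1F)C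
A1 | alternative 1 | (1S,2S)-2-methyl-1-(3,4,5-trimethoxyphenyl)but-3-yn-1-ol | O[C@H](c1cc(OC)c(OC)c(OC)c1)[C@H](C#C)C
A2 | alternative 1 | pentacarbonyl{(1-methoxyethenyl)[(1S,2S)-2-methyl-1-(3,4,5-trimethoxyphenyl)but-3-yn-1-yl]oxymethylidene}chromium | C=C(OC)C(O[C@H](c1cc(OC)c(OC)c(OC)c1)[C@H](C#C)C)=[Cr](=C=O)(=C=O)(=C=O)(=C=O)=C=O
A3 | alternative 1 | (2S,3S)-7-methoxy-3-methyl-2-(3,4,5-trimethoxyphenyl)-2,3-dihydro-1-benzofuran-5-ol | COc1cc(O)cc2c1O[C@H](c1cc(OC)c(OC)c(OC)c1)[C@H]2C
A4 | alternative 2 | methyl 2-{4-[tert-butyl(dimethyl)silyl]oxy-3-methoxy-2-[(3,4,5-trimethoxyphenyl)methoxy]phenyl}-2-diazoacetate | COC(=O)C(=[N+]=[N-])c1ccc(O[Si](C)(C)C(C)(C)C)c(OC)c1OCc1cc(OC)c(OC)c(OC)c1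
A5 | alternative 2 | methyl (2S,3R)-6-[tert-butyl(dimethyl)silyl]oxy-7-methoxy-2-(3,4,5-trimethoxyphenyl)-2,3-dihydro-1-benzofuran-3-carboxylate | CC(C)(C)[Si](C)(C)Oc1ccc2c(c1OC)O[C@H](c1cc(OC)c(OC)c(OC)c1)[C@@H]2C(=O)OC
A6 | alternative 3 | (2S)-7-benzyloxy-8-methoxy-2-(3,4,5-trimethoxyphenyl)-2,3-dihydro-4H-chromen-4-one | O=C1C[C@@H](c2cc(OC)c(OC)c(OC)c2)Oc2c1ccc(OCc1ccccc1)c2OC
A7 | alternative 3 | methyl (2S,3S)-6-benzyloxy-7-methoxy-2-(3,4,5-trimethoxyphenyl)-2,3-dihydro-1-benzofuran-3-carboxylate | c1ccccc1COc1ccc2c(c1OC)O[C@H](c1cc(OC)c(OC)c(OC)c1)[C@H]2C(=O)OC
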